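Over the 12.0 h of the amber run, at constant temperature, starting material fell to 90.4% of its charge, a loss of 9.6 percentage points against a scatter of 0.5 points.

in all of them: reagent 28.6 mM; free catalyst 0.46 mM; impurity 0.16 mM

|  | starting material | remark | time |
|---|---|---|---|
| amber | 11 mM | run made earlier |  |
| autumn | 22 mM |  | 2.5 d |
| winter | 22 mM |  | 5.0 d |

amber run (percent of the starting material charged)

| time / h | target / % | intermediate / % | isomer of the product / % | starting material / % |
|---|---|---|---|---|
| 1.50 | 0.5 | 1.3 | 0.2 | 98.4 |
| 4.00 | 1.8 | 2.1 | 1.0 | 96.8 |
| 8.00 | 2.9 | 3.3 | 0.7 | 93.7 |
| 12.0 | 6.5 | 1.7 | 0 | 90.4 |

(each reading ± 0.5 percentage points)



* which of these there is most of at the end, counted by the starting material in it, autumn (intermediate / isomer of the product / starting material / target)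
* which of these there is most of at the end, counted by the starting material in it, winter (intermediate / isomer of the product / starting material / target)
* how much there is at the end of the one of these that leads, in percent of the starting material charged: autumn
* how much there is at the end of the one of these that leads, in percent of the starting material charged: winter

Replace the curve by one mean: the natural logarithm of charge over remainder, divided by the time, gives 0.00841 /h. This mean loss constant is a pseudo-first-order constant, and it counts in percent of the charge. So it carries from 11 mM to 22 mM, and on to longer times than amber ran, on the assumption of first order in starting material, which amber with its single charge does not test; catalyst, impurity and reagent are charged as in amber.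

Autumn, at 2.5 d, then keeps 60.4% of its starting material, and winter, at 5.0 d, keeps 36.4%. The error of the mean can be checked: the reading at 8.00 h gives 0.00813 /h, and that leaves winter 37.7%. Autumn's converted share is 39.6%, so starting material leads there.

Winter is the weak link. On this reckoning, target passes starting material in winter as long as isomer and intermediate together stay below 27.1%, which is 0.426 of what was converted. Amber's mean isomer reading, 0.475%, lies within the scatter and yields no rate, so this margin is what carries the call. The commitment is starting material at 60.4% in autumn and, weakly, target in winter, somewhere above 36.4%.

The forecast, reckoning with a case where “the absolute rate stays fixed”, named starting material at 68% for autumn and starting material at 50% for winter, so it differs from this reckoning in winter's leader and stands higher in autumn.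

Autumn gives starting material at 61.5%; winter gives target at 43.8%, ahead of starting material at 37.8%. Raising amber's starting material to autumn's charge, with the time held at amber's last reading, leaves target at 6.48% against 6.53%. Winter's remaining starting material corresponds to a mean loss constant of 0.00811 /h, against 0.00841 /h as read from amber's last reading, a gap of 1.4 points in the amount left.

    starting material + free catalyst → free catalyst + intermediate (k = 0.00750 /M/s)
    reagent + free catalyst + intermediate → free catalyst + target (k = 9.90 /M²/s)
    target ⇌ isomer of the product (K = 0.540, k = 2.90 × 10⁻⁶ /s)
    free catalyst + impurity → spent catalyst (k = 10.0 /M/s)

The first step runs in proportion to free catalyst. In a flask like autumn but charged with 1.8 mM of it, free catalyst stands at 91.1% of that charge at the end, against 65.2% of autumn's, so the mean loss constant scales to 0.0460 /h and 2.5 d leaves 6.33% of the starting material. That flask holds 7.02%.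

The data were generated by integration with constants of no real substance.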